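In a one-step world a charge of partner meets substrate once and the sum ends there, but here partner can add to the same substrate up to 3 times, and two of us disagreed about what to freeze.

    substrate + partner → single product (k1 = 0.0062 L mol⁻¹ s⁻¹)
    partner + single product → double product (k2 = 0.0060 L mol⁻¹ s⁻¹)
    partner + double product → triple product (k3 = 0.011 L mol⁻¹ s⁻¹)
    partner → decomposition product (k4 = 2.8 × 10⁻⁶ s⁻¹)

| setting | maple | alder | larch | birch | elm |
|---|---|---|---|---|---|
| substrate | 0.092 M | 0.092 M | 0.092 M | 0.092 M | 0.092 M |
| partner | 0.0500 M | 0.0800 M | 0.120 M | 0.150 M | 0.250 M |
| time | 2.0 h | 2.0 h | 2.0 h | 2.0 h | 2.0 h |

1. amount of triple product at the end, in percent of the substrate charged for maple, alder, larch, birch, elm, in this order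
2. how that number moves from the first to the last of them (falls, then rises / falls all the way / rises, then falls / rises all the way / hardly changes)

- "hardly changes" means that all values lie within two and a half points (for a concentration: within two and a half percent of the largest)
- run time (maple): 2.0 h

My colleague froze the partner level at its charge, the pseudo-first-order view, with time as the clock. In maple, with partner as charged, the half-life of substrate by the first addition is 0.62 h and that of double product by the third addition 0.35 h, both shorter than the run, while decomposition of partner has a half-life of 69 h, far longer than the run. His frozen exposure, the first rate constant times partner charge times time, is 2.23, which on his reckoning leaves 10.8% of the substrate in maple.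

I answered that at that exposure the first addition takes 0.0821 M of partner, more than maple's charge of 0.0500 M. So I froze something else and treated partner as the limiting reagent. My quantity is the partner count, partner charged per substrate charged, 0.543 in maple. The first two constants, 0.0062 L mol⁻¹ s⁻¹ and 0.0060 L mol⁻¹ s⁻¹, are nearly equal, so I let additions fall on substrate like random hits. When a count's worth of additions has been made, I reckon the fraction of substrate left as the exponential of minus the count. I reckon triple product, as a fraction of the substrate charged, as that fraction times the cube of the count over 6, times 1.72, the constants of the second and third steps over the square of the first.

This gives 2.67% for maple, and with counts of 0.870, 1.30, 1.63 and 2.72 it gives 7.91%, 17.2%, 24.3% and 38.0%. I commit to the rise and the lean end, not to elm's figure, for in elm the count stands close to the 3 additions a substrate can take, and triple product takes no further partner.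

The forecast takes the same side and goes higher than I do at the rich end, with 2.6%, 8%, 19%, 30% and 71%, so rises all the way, holding that “its yield depends steeply on how much partner is available”.

The simulation gives 2.60%, 8.02%, 19.3%, 30.2% and 71.3%, so rises all the way, and my colleague's frozen level has its region in the opening of maple, where by 0.200 h his reckoning has 20.0% of the substrate consumed and the flask 16.7%. Held at its charge, partner carries maple to 48.3% triple product instead of 2.60%, the largest single effect. The count of 0.543 in maple puts the substrate left at 58.1% and the count of 0.870 in alder at 41.9%, and after 20.0 h those flasks hold 58.5% and 42.5%.

The numbers of this flask belong to no real substance; no experiment stands behind them.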